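**Retrosynthetic overview**
1. The target, the (3R,4R)-trans-dibenzylbutyrolactone, comes from a 3-(aryl-hydroxymethyl) lactone by removing the benzylic oxygen (acetate, then C–O hydrogenolysis) as the last operation.
2. Key disconnection, C3–C(benzylic): aldol addition of the lithium enolate of (R)-4-(3,4,5-trimethoxybenzyl)butyrolactone to 3,4-dimethoxybenzaldehyde; the C4 substituent directs C3 trans.
3. The (R)-lactone comes from a γ-hydroxy tert-butyl ester, itself from Evans alkylation of the (S)-4-benzyloxazolidinone imide of 3-(3,4,5-trimethoxyphenyl)propanoic acid with tert-butyl bromoacetate (sets C4).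
4. Ring order: only one ring is built, the γ-lactone (step 4), before the aldol; both benzene rings are bought intact.

Assumption: the aldol adduct 14 and its acetate 15 are carried as the mixture of both carbinol epimers, because that center is erased in step 7; acid 1 is bought as such.

**Step 1**
Reactants: 1 3-(3,4,5-trimethoxyphenyl)propanoic acid; 2 (S)-4-benzyl-1,3-oxazolidin-2-one
Product: 4 (S)-4-benzyl-3-[3-(3,4,5-trimethoxyphenyl)propanoyl]-1,3-oxazolidin-2-one, via mixed pivalic anhydride 3 (not isolated)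
Conditions: PivCl (1.1 equiv), Et3N (2.5 equiv), THF, −20 °C, 1 h; then LiCl (1.1 equiv), 2 (1.0 equiv), −20 °C to rt, 12 h
Reagents that add atoms: pivaloyl chloride, `CC(C)(C)C(=O)Cl` (its acyl group is held by 3 only)
Why: N-acylation of the oxazolidinone through a mixed anhydride (acyl transfer) works because the LiCl/Et3N-activated oxazolidinone attacks the unhindered carbonyl of 3 and not the pivaloyl one, and no stereocenter is made or touched.

**Step 2**
Reactants: 4 (S)-4-benzyl-3-[3-(3,4,5-trimethoxyphenyl)propanoyl]-1,3-oxazolidin-2-one; 5 tert-butyl bromoacetate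
Product: 7 tert-butyl (3R)-4-[(4S)-4-benzyl-2-oxo-1,3-oxazolidin-3-yl]-4-oxo-3-(3,4,5-trimethoxybenzyl)butanoate, via sodium Z-enolate 6 (not isolated)
Conditions: NaN(SiMe3)2 (1.1 equiv), THF, −78 °C, 45 min; then 5 (2.0 equiv), −78 to −40 °C, 3 h; aq NH4Cl
Reagents that add atoms: NaN(SiMe3)2, `[Na+].C[Si](C)(C)[N-][Si](C)(C)C` (its sodium is held by 6 only)
Why: In this Evans auxiliary-controlled enolate alkylation the chelated Z-enolate 6 is shielded on one face by the benzyl group of the (S)-oxazolidinone, so the bromoacetate enters from the open face and sets the new center as R (the later C4 of the lactone), the minor diastereomer being removed by chromatography.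

**Step 3**
Reactants: 7 tert-butyl (3R)-4-[(4S)-4-benzyl-2-oxo-1,3-oxazolidin-3-yl]-4-oxo-3-(3,4,5-trimethoxybenzyl)butanoate
Product: 8 tert-butyl (3R)-3-(hydroxymethyl)-4-(3,4,5-trimethoxyphenyl)butanoate
Conditions: LiBH4 (1.5 equiv), MeOH (1.5 equiv), THF, 0 °C, 2 h; aqueous work-up
Reagents that add atoms: none
Why: Reductive cleavage of the N-acyl oxazolidinone by LiBH4 (hydride reduction of the activated exocyclic imide carbonyl) gives the primary alcohol and frees the auxiliary, while the hindered tert-butyl ester is not reduced at 0 °C and the stereocenter, never deprotonated, keeps its configuration.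

**Step 4**
Reactants: 8 tert-butyl (3R)-3-(hydroxymethyl)-4-(3,4,5-trimethoxyphenyl)butanoate
Product: 10 (R)-4-(3,4,5-trimethoxybenzyl)dihydrofuran-2(3H)-one, via hydroxy acid 9 (not isolated)
Conditions: p-TsOH·H2O (0.1 equiv), toluene, 90 °C, 2 h
Reagents that add atoms: none
Why: Acid-catalysed tert-butyl ester cleavage (loss of isobutene) followed by spontaneous lactonisation of the γ-hydroxy acid 9 closes the five-membered ring without touching the stereocenter, which is not α to the carbonyl.

**Step 5**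
Reactants: 10 (R)-4-(3,4,5-trimethoxybenzyl)dihydrofuran-2(3H)-one; 11 3,4-dimethoxybenzaldehyde
Product: 14 (3S,4R)-3-[(3,4-dimethoxyphenyl)(hydroxy)methyl]-4-(3,4,5-trimethoxybenzyl)dihydrofuran-2(3H)-one as a mixture of carbinol epimers, via lithium enolate 12 (not isolated), via lithium aldolate 13 (not isolated)
Conditions: LiN(SiMe3)2 (1.1 equiv), THF, −78 °C, 45 min; then 11 (1.2 equiv), −78 °C, 1 h; AcOH (1.5 equiv) at −78 °C
Reagents that add atoms: LiN(SiMe3)2, `[Li+].C[Si](C)(C)[N-][Si](C)(C)C` (its lithium is held by 12 and 13 only)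
Why: In this intermolecular aldol addition of a lactone lithium enolate to an aromatic aldehyde, the aldehyde attacks C3 of 12 on the face anti to the C4 benzyl group, which sets C3 trans to C4 (the relationship of the target), while the carbinol center forms unselectively and is removed later, and the cold AcOH quench prevents retro-aldol.

**Step 6**
Reactants: 14 (3S,4R)-3-[(3,4-dimethoxyphenyl)(hydroxy)methyl]-4-(3,4,5-trimethoxybenzyl)dihydrofuran-2(3H)-one
Product: 15 (3,4-dimethoxyphenyl)[(3S,4R)-2-oxo-4-(3,4,5-trimethoxybenzyl)tetrahydrofuran-3-yl]methyl acetate (both carbinol epimers)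
Conditions: Ac2O (2 equiv), pyridine (4 equiv), DMAP (0.05 equiv), CH2Cl2, 0 °C to rt, 3 h
Reagents that add atoms: acetic anhydride, `CC(=O)OC(C)=O`
Why: DMAP-catalysed O-acetylation (nucleophilic acyl transfer) turns the benzylic hydroxyl into an acetate that is cleaved easily under neutral hydrogenolysis, and the mild base neither epimerises C3 nor eliminates.

**Step 7**
Reactants: 15 (3,4-dimethoxyphenyl)[(3S,4R)-2-oxo-4-(3,4,5-trimethoxybenzyl)tetrahydrofuran-3-yl]methyl acetate
Product: 16 (3R,4R)-3-(3,4-dimethoxybenzyl)-4-(3,4,5-trimethoxybenzyl)dihydrofuran-2(3H)-one (target)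
Conditions: H2 (3 bar), 10% Pd/C, EtOAc/EtOH 1:1, rt, 12 h
Reagents that add atoms: none
Why: Heterogeneous palladium-catalysed hydrogenolysis of the electron-rich benzylic C–O bond replaces the acetoxy group by hydrogen under neutral conditions, so no benzylic cation can close onto the trimethoxyphenyl ring, and the trans C3 and C4 centers, not involved in the reaction, are retained.

**Compound list**
```
1 | 3-(3,4,5-trimethoxyphenyl)propanoic acid | COc1cc(CCC(=O)O)cc(OC)c1OC | starting material
2 | (S)-4-benzyl-1,3-oxazolidin-2-one | O=C1N[C@@H](Cc2ccccc2)CO1 | starting material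
3 | 2,2-dimethylpropanoic 3-(3,4,5-trimethoxyphenyl)propanoic anhydride (mixed pivalic anhydride, formed in the flask) | COc1cc(CCC(=O)OC(=O)C(C)(C)C)cc(OC)c1OC | intermediate
4 | (S)-4-benzyl-3-[3-(3,4,5-trimethoxyphenyl)propanoyl]-1,3-oxazolidin-2-one | COc1cc(CCC(=O)N2C(=O)OC[C@@H]2Cc2ccccc2)cc(OC)c1OC | intermediate
5 | tert-butyl bromoacetate | CC(C)(C)OC(=O)CBr | starting material
6 | sodium (Z)-1-[(4S)-4-benzyl-2-oxo-1,3-oxazolidin-3-yl]-3-(3,4,5-trimethoxyphenyl)prop-1-en-1-olate (formed in the flask) | [Na+].[O-]/C(=C\Cc1cc(OC)c(OC)c(OC)c1)N1C(=O)OC[C@@H]1Cc1ccccc1 | intermediate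
7 | tert-butyl (3R)-4-[(4S)-4-benzyl-2-oxo-1,3-oxazolidin-3-yl]-4-oxo-3-(3,4,5-trimethoxybenzyl)butanoate | COc1cc(C[C@H](CC(=O)OC(C)(C)C)C(=O)N2C(=O)OC[C@@H]2Cc2ccccc2)cc(OC)c1OC | intermediate
8 | tert-butyl (3R)-3-(hydroxymethyl)-4-(3,4,5-trimethoxyphenyl)butanoate | COc1cc(C[C@H](CC(=O)OC(C)(C)C)CO)cc(OC)c1OC | intermediate
9 | (3R)-4-hydroxy-3-(3,4,5-trimethoxybenzyl)butanoic acid (formed in the flask) | COc1cc(C[C@H](CC(=O)O)CO)cc(OC)c1OC | intermediate
10 | (R)-4-(3,4,5-trimethoxybenzyl)dihydrofuran-2(3H)-one | O=C1C[C@@H](Cc2cc(OC)c(OC)c(OC)c2)CO1 | intermediate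
11 | 3,4-dimethoxybenzaldehyde | COc1ccc(C=O)cc1OC | starting material
12 | lithium (4R)-4-(3,4,5-trimethoxybenzyl)-4,5-dihydrofuran-2-olate (formed in the flask) | [Li+].[O-]C1=C[C@@H](Cc2cc(OC)c(OC)c(OC)c2)CO1 | intermediate
13 | lithium (3,4-dimethoxyphenyl)[(3S,4R)-2-oxo-4-(3,4,5-trimethoxybenzyl)tetrahydrofuran-3-yl]methanolate, both carbinol epimers (formed in the flask) | [Li+].COc1ccc(C([O-])[C@H]2C(=O)OC[C@@H]2Cc2cc(OC)c(OC)c(OC)c2)cc1OC | intermediate
14 | (3S,4R)-3-[(3,4-dimethoxyphenyl)(hydroxy)methyl]-4-(3,4,5-trimethoxybenzyl)dihydrofuran-2(3H)-one, both carbinol epimers | COc1ccc(C(O)[C@H]2C(=O)OC[C@@H]2Cc2cc(OC)c(OC)c(OC)c2)cc1OC | intermediate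
15 | (3,4-dimethoxyphenyl)[(3S,4R)-2-oxo-4-(3,4,5-trimethoxybenzyl)tetrahydrofuran-3-yl]methyl acetate, both carbinol epimers | COc1ccc(C(OC(C)=O)[C@H]2C(=O)OC[C@@H]2Cc2cc(OC)c(OC)c(OC)c2)cc1OC | intermediate
16 | (3R,4R)-3-(3,4-dimethoxybenzyl)-4-(3,4,5-trimethoxybenzyl)dihydrofuran-2(3H)-one | COc1ccc(C[C@H]2C(=O)OC[C@@H]2Cc2cc(OC)c(OC)c(OC)c2)cc1OC | target
```

**Summary**
Total step count: 7.
Longest linear sequence: 7 steps (1 to 16); 2, 5 and 11 are bought.

The three steps most likely to fail:

- **Reductive removal of the auxiliary (step 3).** The risk is hydride attack at the ring carbonyl of the oxazolidinone, or lactonisation in the flask followed by over-reduction to a diol. The fallback sets out from 7: LiOH/H2O2 in THF–H2O at 0 °C hydrolyses the imide to (2R)-4-tert-butoxy-4-oxo-2-(3,4,5-trimethoxybenzyl)butanoic acid F1, and BH3·SMe2 in THF (0 °C to rt) then reduces only the free carboxylic acid. This comes back to the route at 8.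

- **Aldol addition (step 5).** The risk is retro-aldol or dehydration of the lithium aldolate, or incomplete conversion. The fallback sets out from 10 and makes the same C3–C bond by a crossed Claisen acylation. The enolate of 10 (2.1 equiv LiN(SiMe3)2, THF, −78 °C) is acylated by 3,4-dimethoxybenzoyl chloride to the β-keto lactone (3S,4R)-3-(3,4-dimethoxybenzoyl)-4-(3,4,5-trimethoxybenzyl)dihydrofuran-2(3H)-one F2, whose acidic C3 settles trans to the C4 benzyl group. NaBH4 in MeOH at −20 °C then reduces only the aryl ketone, and the route is rejoined at 14.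

- **Hydrogenolysis (step 7).** The risk is slow C–O cleavage, or loss of AcOH to the benzylidene lactone, whose hydrogenation would give cis/trans mixtures. The fallback sets out from 14 and deoxygenates by a radical path (Barton–McCombie). Phenyl chlorothionoformate, pyridine and DMAP in CH2Cl2 give O-[(3,4-dimethoxyphenyl)((3S,4R)-2-oxo-4-(3,4,5-trimethoxybenzyl)tetrahydrofuran-3-yl)methyl] O-phenyl carbonothioate F3. Bu3SnH and AIBN in toluene at 90 °C then reduce the benzylic radical to the methylene group without touching C3 or C4, and the route is rejoined at 16.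

**Further compounds**
```
F1 | step 3 | (2R)-4-tert-butoxy-4-oxo-2-(3,4,5-trimethoxybenzyl)butanoic acid | COc1cc(C[C@H](CC(=O)OC(C)(C)C)C(=O)O)cc(OC)c1OC
F2 | step 5 | (3S,4R)-3-(3,4-dimethoxybenzoyl)-4-(3,4,5-trimethoxybenzyl)dihydrofuran-2(3H)-one | COc1ccc(C(=O)[C@H]2C(=O)OC[C@@H]2Cc2cc(OC)c(OC)c(OC)c2)cc1OC
F3 | step 7 | O-[(3,4-dimethoxyphenyl)((3S,4R)-2-oxo-4-(3,4,5-trimethoxybenzyl)tetrahydrofuran-3-yl)methyl] O-phenyl carbonothioate, both carbinol epimers | COc1ccc(C(OC(=S)Oc2ccccc2)[C@H]2C(=O)OC[C@@H]2Cc2cc(OC)c(OC)c(OC)c2)cc1OC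
```
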